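**Leave it shut.** We leave the summer flask closed until 64 h and add nothing to it. It was charged with substrate, coupling partner and free catalyst, and stands beside these earlier runs:

common to all: free catalyst 0.0150 M
- dawn: substrate 0.150 M; coupling partner 0.120 M
- midnight: substrate 0.0750 M; coupling partner 0.0450 M
- spring: substrate 0.150 M; coupling partner 0.360 M
- summer: substrate 0.150 M; coupling partner 0.870 M; time 64 h

| run | time / h | [substrate] / M |
|---|---|---|
| dawn run | 11 | 0.1123 |
| dawn run | 21 | 0.1013 |
| dawn run | 32 | 0.0975 |
| dawn run | 43 | 0.0953 |
| dawn run | 53 | 0.0938 |
| dawn run | 64 | 0.0927 |
| midnight run | 11 | 0.0644 |
| midnight run | 21 | 0.0595 |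
| midnight run | 32 | 0.0577 |
| midnight run | 43 | 0.0562 |
| midnight run | 53 | 0.0572 |
| midnight run | 64 | 0.0551 |
| spring run | 11 | 0.0847 |
| spring run | 21 | 0.0809 |
| spring run | 32 | 0.0794 |
| spring run | 43 | 0.0792 |
| spring run | 53 | 0.0773 |
| spring run | 64 | 0.0791 |

(scatter of a reading: 8 × 10⁻⁴ M)

- Overall: substrate + coupling partner -> target, with free catalyst as catalyst.
- Constant volume, constant temperature.
- Bound and free are read together.
- An order is taken over about fifteen percent of the charge, up and down.

- the exponent of [substrate] in the starting rate at the charge of the dawn run (at the point where two percent of the substrate have become target) (one fixed amount of target, the same in the runs compared)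
- the exponent of [coupling partner] in the starting rate at the charge of the dawn run (at the point where two percent of the substrate have become target)
- substrate in the summer run at 64 h, as a share of the substrate charged

**Where spring stopped.** The spring run reads flat, its readings from 43 h on averaging 0.0785 M of [substrate]. It has turned 0.0715 M of substrate against 0.360 M of coupling partner charged, so we read this stop as the end of the catalyst. That reading gives 43.1 /M: this is the catalyst capacity, the natural logarithm of substrate charged over substrate left at the stop, per catalyst charged.

**On your return.** We assume that the rate of coupling over the rate of catalyst death is proportional to [substrate] and does not depend on [coupling partner]. The summer run, with 0.0150 M of free catalyst, should then hold 52.4% of its substrate at 64 h, or 0.0785 M.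

**The forecast.** The forecast gives 51%, within 42% to 57%, a little below our figure, with exponents of 0.9 in [substrate] and 0.9 in [coupling partner]. Its ground is that “the catalyst dies, mainly through coupling partner”.

**What came.** The simulation gives 52.3% for the summer run, with exponents of 0.67 in [substrate] and 1.0 in [coupling partner].

    free catalyst + substrate ⇌ catalyst-substrate complex, settled at all times (4.510 /M)
    catalyst-substrate complex + coupling partner → target + free catalyst (10.22 /M/h)
    coupling partner → lost reagent (0.02894 /h)
    free catalyst + coupling partner → spent catalyst + coupling partner (1.044 /M/h)

**Why it stops.** The summer run stops through the conversion of free catalyst by coupling partner: without that step its substrate at 64 h is 0% instead of 52.3%, while the loss of coupling partner to lost reagent makes no difference there. At 64 h the summer run has used 100% of the capacity read from the spring run. The midnight run, at its last reading, has used 47.6%.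

The runs are simulated with made-up constants; the scatter is artificial.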